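## Retrosynthetic overview

1. Target 20 comes from 19 by global desilylation. Cutting C3–C4 of ring C in 19 gives 18, an achiral isomer in which ring A carries the C4 formyl group and O1 carries the enol ether C2(=C3H2)–ring B. An enantioselective rhodium hydroacylation closes ring C, creates the C4 ketone and sets C2 in one isomerisation.
2. Enabling feature: in ring C, C2 bears both O1 and ring B while C3 is a bare CH2. C2=C3 can therefore exist as a 1,1-disubstituted aryl enol ether, held by O1–C8a–C4a next to the formyl carbon C4. Its fully substituted C2 blocks the exo (benzofuranone) path.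
3. 18 comes from bromo ether 17 by loss of HBr. 17 comes from a Mitsunobu O1–C2 union of ring A salicylaldehyde 8 with ring B bromohydrin 16.
4. 8 comes from gallaldehyde 1. O7/O8 are tied as a di-tert-butylsilylene, the CHO becomes O5 by Baeyer–Villiger oxidation, and the C4 carbon enters by OH-directed ortho-formylation at C4a.
5. 16 comes from acetophenone 9 and bromide 11 (Negishi coupling, bromination, reduction). Rings A and B are bought, the silylene ring is temporary (steps 1 to 12), and ring C is the only ring of the target that is built, last.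

Key step: step 11

Remark: flavanone numbering (O1, C2, C3, C4, C4a, C5–C8, C8a; ring B primed) is used for all intermediates.

Assumption: DTBM-SEGPHOS is used as the ligand enantiomer that leads to (2S). The sense of induction on this substrate class is not known.

## Route

Step 1
Reactants: 1 3,4,5-trihydroxybenzaldehyde (dried)
Product: 3 2,2-di-tert-butyl-6-formyl-1,3,2-benzodioxasilol-4-yl acetate, via free phenol 2 (not isolated)
Conditions: tBu2Si(OTf)2, 2,6-lutidine, DMF, 0 °C; then Ac2O, DMAP (cat.), 0 °C to rt
Reagents that add atoms: di-tert-butylsilyl bis(trifluoromethanesulfonate), CC(C)(C)[Si](OS(=O)(=O)C(F)(F)F)(OS(=O)(=O)C(F)(F)F)C(C)(C)C; acetic anhydride, CC(=O)OC(C)=O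
Why: Cyclic silylene protection of a catechol can only bridge two neighbouring oxygens and the two possible pairs of the symmetric pyrogallol unit are equivalent, so one phenol 2 should form, and its last OH (the later O1) is blocked in the same flask by DMAP-catalysed acetylation.

Step 2
Reactants: 3 2,2-di-tert-butyl-6-formyl-1,3,2-benzodioxasilol-4-yl acetate
Product: 5 2,2-di-tert-butyl-6-hydroxy-1,3,2-benzodioxasilol-4-yl acetate, via aryl formate 4 (not isolated)
Conditions: mCPBA, CH2Cl2, 0 °C to rt; aq. Na2S2O3/NaHCO3 wash; then n-BuNH2 (1 equiv), CH2Cl2, 0 °C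
Reagents that add atoms: 3-chloroperbenzoic acid, O=C(OO)c1cccc(Cl)c1
Why: Baeyer–Villiger oxidation of a benzaldehyde with a para oxygen donor shifts the aryl group to oxygen, and aminolysis cleaves the aryl formate 4 much faster than the aryl acetate, so only O5–H is set free while the silylene sees neither acid nor alkoxide.

Step 3
Reactants: 5 2,2-di-tert-butyl-6-hydroxy-1,3,2-benzodioxasilol-4-yl acetate
Product: 7 6-[(tert-butyldimethylsilyl)oxy]-2,2-di-tert-butyl-1,3,2-benzodioxasilol-4-ol, via silyl ether acetate 6 (not isolated)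
Conditions: TBSCl (1.05 equiv), imidazole, CH2Cl2, 0 °C to rt; then pyrrolidine, rt
Reagents that add atoms: tert-butyldimethylsilyl chloride, CC(C)(C)[Si](C)(C)Cl
Why: Standard silylation of the only free phenol is followed by aminolysis of the phenolic acetate, to which aryl silyl ethers are inert, and the freed O1–H cannot pick up silicon from O8 because the five-membered silylene ring holds the silicon atom far from O1.

Step 4
Reactants: 7 6-[(tert-butyldimethylsilyl)oxy]-2,2-di-tert-butyl-1,3,2-benzodioxasilol-4-ol
Product: 8 6-[(tert-butyldimethylsilyl)oxy]-2,2-di-tert-butyl-4-hydroxy-1,3,2-benzodioxasilole-5-carbaldehyde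
Conditions: MgCl2, Et3N, (CH2O)n, THF, reflux; cold aq. citric acid work-up
Reagents that add atoms: paraformaldehyde, written as formaldehyde, C=O
Why: Casnati–Skattebøl ortho-formylation passes formaldehyde to the ring inside a magnesium phenoxide complex and therefore attacks only ortho to O1–H, where C4a is the single free position, so the open para carbon C6 should stay untouched.

Step 5
Reactants: 9 1-(3-bromo-4-hydroxyphenyl)ethan-1-one
Product: 10 1-{3-bromo-4-[(tert-butyldimethylsilyl)oxy]phenyl}ethan-1-one
Conditions: TBSCl, imidazole, DMF, rt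
Reagents that add atoms: tert-butyldimethylsilyl chloride, CC(C)(C)[Si](C)(C)Cl
Why: Routine imidazole-promoted silylation of a phenol, chosen so that all phenol protecting groups fall to fluoride in the last step.

Step 6
Reactants: 10 1-{3-bromo-4-[(tert-butyldimethylsilyl)oxy]phenyl}ethan-1-one; 11 4-bromo-2-methylbut-1-ene
Product: 13 1-{4-[(tert-butyldimethylsilyl)oxy]-3-(3-methylbut-3-en-1-yl)phenyl}ethan-1-one, via organozinc bromide 12 (not isolated)
Conditions: 11, Zn dust, LiCl, THF, 45 °C; then 10, Pd(OAc)2 (2 mol%), SPhos (4 mol%), THF, rt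
Reagents that add atoms: zinc dust, [Zn] (kept only in 12)
Why: Negishi coupling of a primary alkylzinc halide with an aryl bromide, in which the bulky biaryl phosphine speeds reductive elimination over beta-hydride elimination and the organozinc reagent leaves the ketone alone.

Step 7
Reactants: 13 1-{4-[(tert-butyldimethylsilyl)oxy]-3-(3-methylbut-3-en-1-yl)phenyl}ethan-1-one
Product: 15 2-bromo-1-{4-[(tert-butyldimethylsilyl)oxy]-3-(3-methylbut-3-en-1-yl)phenyl}ethan-1-one, via trimethylsilyl enol ether 14 (not isolated)
Conditions: Me3SiOTf, Et3N, CH2Cl2, 0 °C; crude 14, NBS (1.0 equiv), THF, −78 °C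
Reagents that add atoms: trimethylsilyl triflate, C[Si](C)(C)OS(=O)(=O)C(F)(F)F (kept only in 14); N-bromosuccinimide, O=C1CCC(=O)N1Br
Why: Alpha-bromination of a ketone by way of its enol silane, which is far more nucleophilic than the 1,1-dialkyl alkene of the side chain and so takes up the one equivalent of electrophilic bromine at low temperature.

Step 8
Reactants: 15 2-bromo-1-{4-[(tert-butyldimethylsilyl)oxy]-3-(3-methylbut-3-en-1-yl)phenyl}ethan-1-one
Product: 16 racemic 2-bromo-1-{4-[(tert-butyldimethylsilyl)oxy]-3-(3-methylbut-3-en-1-yl)phenyl}ethan-1-ol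
Conditions: NaBH4, THF/MeOH, −20 °C; AcOH quench
Reagents that add atoms: none
Why: Borohydride reduction of an alpha-bromo ketone at low temperature with an acidic quench stops at the bromohydrin without epoxide closure, and the racemate is all that is needed because this stereocentre is erased in step 10.

Step 9
Reactants: 8 6-[(tert-butyldimethylsilyl)oxy]-2,2-di-tert-butyl-4-hydroxy-1,3,2-benzodioxasilole-5-carbaldehyde; 16 racemic bromohydrin
Product: 17 racemic 4-(2-bromo-1-{4-[(tert-butyldimethylsilyl)oxy]-3-(3-methylbut-3-en-1-yl)phenyl}ethoxy)-6-[(tert-butyldimethylsilyl)oxy]-2,2-di-tert-butyl-1,3,2-benzodioxasilole-5-carbaldehyde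
Conditions: PPh3, DIAD, toluene, 0 °C to rt
Reagents that add atoms: none
Why: Mitsunobu etherification suits the acidic chelated phenol 8 and forms O1–C2 under neutral conditions that spare the aldehyde, the primary bromide and all silyl groups, the steric course being irrelevant here.

Step 10
Reactants: 17 racemic bromo ether aldehyde
Product: 18 4-[(1-{4-[(tert-butyldimethylsilyl)oxy]-3-(3-methylbut-3-en-1-yl)phenyl}ethenyl)oxy]-6-[(tert-butyldimethylsilyl)oxy]-2,2-di-tert-butyl-1,3,2-benzodioxasilole-5-carbaldehyde (achiral)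
Conditions: DBU, toluene, 70 °C; filtration through Et3N-washed silica
Reagents that add atoms: none
Why: E2 dehydrobromination with an amidine base, in which the only hydrogen beta to bromine is the benzylic, oxygen-bearing C2–H, so the alpha-aryloxystyrene is the single possible alkene and the non-enolisable aldehyde tolerates the base.

Step 11
Reactants: 18 formyl enol ether
Product: 19 (2S)-5-[(tert-butyldimethylsilyl)oxy]-2-{4-[(tert-butyldimethylsilyl)oxy]-3-(3-methylbut-3-en-1-yl)phenyl}-7,8-[(di-tert-butylsilanediyl)bis(oxy)]-2,3-dihydro-4H-chromen-4-one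
Conditions: [Rh(cod)Cl]2 (2.5 mol%), the appropriate enantiomer of DTBM-SEGPHOS (5 mol%), NaB[3,5-(CF3)2C6H3]4 (5 mol%), 2,6-di-tert-butylpyridine (10 mol%), 1,4-dioxane, 60–80 °C, argon
Reagents that add atoms: none
Why: Proposed new method: monovalent rhodium adds oxidatively into the formyl C4–H bond of 18, the acyl rhodium hydride binds the tethered C2=C3 enol ether, hydride migrates to C2 while rhodium takes the CH2 terminus C3, and C–C reductive elimination from the seven-membered acyl alkyl rhodacycle joins C3 to C4 and returns the catalyst. The closest known reaction type is the enantioselective intramolecular alkene hydroacylation of ortho-(2-substituted allyl)benzaldehydes to 3-substituted tetralones with the same cationic rhodium/bulky bisphosphine catalysts; new here is O1 in place of the benzylic CH2, which makes the alkene an alpha-aryloxystyrene, a substrate class not yet shown for this reaction. Ring C closes in a formal 6-endo-trig mode (acyl carbon to the alkene terminus), and no other ring is formed. The one new stereocentre, C2, arises when hydride is delivered to one face of the bound alkene, and the face is chosen by the axially chiral bisphosphine, which must tell ring B from the tether oxygen O1 at the prochiral carbon; because insertion may be reversible, the faster reductive elimination of one diastereomeric rhodacycle may add to the selection. Regioselectivity (flavanone against 2-aryl-2-methylbenzofuran-3-one) is secured by the fully substituted C2, since the exo path needs a tertiary alkyl rhodium and a reductive elimination that builds a quaternary carbon; decarbonylation is held back by chelation of the alkene, C2=C3 has no allylic hydrogen and so cannot isomerise away, and the remote 1,1-dialkyl alkene of the side chain cannot chelate to the acyl rhodium centre. The hindered pyridine traps adventitious acid, which would otherwise drive a Prins-type attack of the nucleophilic C3 on the aldehyde.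

Step 12
Reactants: 19 protected (2S)-flavanone
Product: 20 (2S)-5,7,8-trihydroxy-2-[4-hydroxy-3-(3-methylbut-3-en-1-yl)phenyl]-2,3-dihydro-4H-chromen-4-one (target)
Conditions: HF·pyridine, pyridine, THF, 0 °C to rt, argon; pH 6 phosphate buffer work-up
Reagents that add atoms: none
Why: Fluoride-driven cleavage of the two aryl silyl ethers and the silylene in a weakly acidic buffered medium avoids both the phenoxide-triggered ring opening to the chalcone (which would racemise C2 and allow reclosure on O5) and the strong acid that would shift or cyclise the side-chain alkene.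

## Compound list

1 | 3,4,5-trihydroxybenzaldehyde | O=Cc1cc(O)c(O)c(O)c1 | starting material
2 | 2,2-di-tert-butyl-4-hydroxy-1,3,2-benzodioxasilole-6-carbaldehyde | O=Cc1cc(O)c2O[Si](C(C)(C)C)(C(C)(C)C)Oc2c1 | intermediate
3 | 2,2-di-tert-butyl-6-formyl-1,3,2-benzodioxasilol-4-yl acetate | CC(=O)Oc1cc(C=O)cc2O[Si](C(C)(C)C)(C(C)(C)C)Oc12 | intermediate
4 | 2,2-di-tert-butyl-6-(formyloxy)-1,3,2-benzodioxasilol-4-yl acetate | CC(=O)Oc1cc(OC=O)cc2O[Si](C(C)(C)C)(C(C)(C)C)Oc12 | intermediate
5 | 2,2-di-tert-butyl-6-hydroxy-1,3,2-benzodioxasilol-4-yl acetate | CC(=O)Oc1cc(O)cc2O[Si](C(C)(C)C)(C(C)(C)C)Oc12 | intermediate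
6 | 6-[(tert-butyldimethylsilyl)oxy]-2,2-di-tert-butyl-1,3,2-benzodioxasilol-4-yl acetate | CC(=O)Oc1cc(O[Si](C)(C)C(C)(C)C)cc2O[Si](C(C)(C)C)(C(C)(C)C)Oc12 | intermediate
7 | 6-[(tert-butyldimethylsilyl)oxy]-2,2-di-tert-butyl-1,3,2-benzodioxasilol-4-ol | Oc1cc(O[Si](C)(C)C(C)(C)C)cc2O[Si](C(C)(C)C)(C(C)(C)C)Oc12 | intermediate
8 | 6-[(tert-butyldimethylsilyl)oxy]-2,2-di-tert-butyl-4-hydroxy-1,3,2-benzodioxasilole-5-carbaldehyde | O=Cc1c(O)c2O[Si](C(C)(C)C)(C(C)(C)C)Oc2cc1O[Si](C)(C)C(C)(C)C | intermediate
9 | 1-(3-bromo-4-hydroxyphenyl)ethan-1-one | CC(=O)c1ccc(O)c(Br)c1 | starting material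
10 | 1-{3-bromo-4-[(tert-butyldimethylsilyl)oxy]phenyl}ethan-1-one | CC(=O)c1ccc(O[Si](C)(C)C(C)(C)C)c(Br)c1 | intermediate
11 | 4-bromo-2-methylbut-1-ene | C=C(C)CCBr | starting material
12 | bromo(3-methylbut-3-en-1-yl)zinc | C=C(C)CC[Zn]Br | intermediate
13 | 1-{4-[(tert-butyldimethylsilyl)oxy]-3-(3-methylbut-3-en-1-yl)phenyl}ethan-1-one | C=C(C)CCc1cc(C(C)=O)ccc1O[Si](C)(C)C(C)(C)C | intermediate
14 | trimethylsilyl enol ether of 13 | C=C(C)CCc1cc(C(=C)O[Si](C)(C)C)ccc1O[Si](C)(C)C(C)(C)C | intermediate
15 | 2-bromo-1-{4-[(tert-butyldimethylsilyl)oxy]-3-(3-methylbut-3-en-1-yl)phenyl}ethan-1-one | C=C(C)CCc1cc(C(=O)CBr)ccc1O[Si](C)(C)C(C)(C)C | intermediate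
16 | racemic 2-bromo-1-{4-[(tert-butyldimethylsilyl)oxy]-3-(3-methylbut-3-en-1-yl)phenyl}ethan-1-ol | C=C(C)CCc1cc(C(O)CBr)ccc1O[Si](C)(C)C(C)(C)C | intermediate
17 | racemic bromo ether aldehyde (O1–C2 joined, C3 as CH2Br) | C=C(C)CCc1cc(C(CBr)Oc2c(C=O)c(O[Si](C)(C)C(C)(C)C)cc3O[Si](C(C)(C)C)(C(C)(C)C)Oc23)ccc1O[Si](C)(C)C(C)(C)C | intermediate
18 | formyl enol ether (alpha-aryloxystyrene, achiral) | C=C(C)CCc1cc(C(=C)Oc2c(C=O)c(O[Si](C)(C)C(C)(C)C)cc3O[Si](C(C)(C)C)(C(C)(C)C)Oc23)ccc1O[Si](C)(C)C(C)(C)C | intermediate
19 | (2S)-flavanone with 5-OTBS, 4'-OTBS and 7,8-O,O-di-tert-butylsilylene | C=C(C)CCc1cc([C@@H]2CC(=O)c3c(O[Si](C)(C)C(C)(C)C)cc4O[Si](C(C)(C)C)(C(C)(C)C)Oc4c3O2)ccc1O[Si](C)(C)C(C)(C)C | intermediate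
20 | (2S)-5,7,8-trihydroxy-2-[4-hydroxy-3-(3-methylbut-3-en-1-yl)phenyl]-2,3-dihydro-4H-chromen-4-one | C=C(C)CCc1cc([C@@H]2CC(=O)c3c(O)cc(O)c(O)c3O2)ccc1O | target

## Step count and risks

Total step count: 12.
Longest linear sequence: 8 steps (1–4, then 9–12). The ring B branch (5–8, then 9–12) is equally long.

Steps most likely to fail:

**1. Step 11 (proposed new method).**
- What may go wrong: oxidative addition at the doubly ortho-substituted formyl group may be slow. The acyl rhodium hydride may decarbonylate. The alkyl rhodium may lose the beta-aryloxy group. Face selection at the enol ether may be poor.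
- Fallback (known chemistry): it sets out from 15 and 8 and comes back at 19.
- Corey–Bakshi–Shibata reduction of 15 with (S)-2-methyl-CBS-oxazaborolidine and BH3·SMe2 should give (S)-2-bromo-1-{4-[(tert-butyldimethylsilyl)oxy]-3-(3-methylbut-3-en-1-yl)phenyl}ethan-1-ol F1.
- Mitsunobu etherification of F1 with 8 (PPh3, DIAD, toluene, low temperature) should proceed with inversion to the (R)-enantiomer of bromo ether 17 F2.
- An N-heterocyclic carbene then closes C3–C4 (3-benzyl-5-(2-hydroxyethyl)-4-methylthiazolium chloride, iPr2NEt, THF, 40 °C). The Breslow intermediate of the formyl group displaces the primary bromide in an intramolecular SN2 reaction. This closure is known for 2-(2-haloethoxy)benzaldehydes, which give chroman-4-ones. The preset stereocentre is not touched, so 19 should result.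

**2. Step 9.**
- What may go wrong: substitution at the crowded, chelated phenol may be slow. The electron-rich benzylic oxyphosphonium ion may ionise, which leads to carbon alkylation at C6 or to loss of a proton.
- Fallback: it sets out from 16 and 8 and comes back at 18.
- NaH in THF at 0 °C should close 16 to racemic 2-{4-[(tert-butyldimethylsilyl)oxy]-3-(3-methylbut-3-en-1-yl)phenyl}oxirane F3.
- Lewis acid-assisted opening with phenol 8 (Zn(OTf)2, 10 mol%, CH2Cl2, −20 °C) should take place at the donor-stabilised benzylic carbon and give the primary alcohol analogue of 17 F4.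
- Mesylation (MsCl, Et3N, CH2Cl2, 0 °C) gives the mesylate analogue of 17 F5. DBU in toluene at 80 °C then eliminates it to 18.

**3. Step 4.**
- What may go wrong: attack at the carbon flanked by the silyloxy group may be sluggish. A silyl group may be lost in the hot amine/magnesium alkoxide medium.
- Fallback: it sets out from 7 and comes back at 8.
- Boronic acid-templated ortho-hydroxymethylation (PhB(OH)2, (CH2O)n, propionic acid cat., toluene, reflux with water removal) should give the 2-phenyl-4H-1,3,2-benzodioxaborin of 7 F6.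
- Exchange with propane-1,3-diol in THF at rt frees the salicyl alcohol analogue of 8 F7.
- MnO2 in CH2Cl2 oxidises the benzylic alcohol under neutral conditions to 8.

## Further compounds

F1 | step 11 | (S)-2-bromo-1-{4-[(tert-butyldimethylsilyl)oxy]-3-(3-methylbut-3-en-1-yl)phenyl}ethan-1-ol | C=C(C)CCc1cc([C@H](O)CBr)ccc1O[Si](C)(C)C(C)(C)C
F2 | step 11 | (R)-enantiomer of bromo ether 17 | C=C(C)CCc1cc([C@H](CBr)Oc2c(C=O)c(O[Si](C)(C)C(C)(C)C)cc3O[Si](C(C)(C)C)(C(C)(C)C)Oc23)ccc1O[Si](C)(C)C(C)(C)C
F3 | step 9 | racemic 2-{4-[(tert-butyldimethylsilyl)oxy]-3-(3-methylbut-3-en-1-yl)phenyl}oxirane | C=C(C)CCc1cc(C2CO2)ccc1O[Si](C)(C)C(C)(C)C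
F4 | step 9 | primary alcohol analogue of 17 (CH2OH in place of CH2Br, racemic) | C=C(C)CCc1cc(C(CO)Oc2c(C=O)c(O[Si](C)(C)C(C)(C)C)cc3O[Si](C(C)(C)C)(C(C)(C)C)Oc23)ccc1O[Si](C)(C)C(C)(C)C
F5 | step 9 | mesylate analogue of 17 (CH2OMs in place of CH2Br, racemic) | C=C(C)CCc1cc(C(COS(C)(=O)=O)Oc2c(C=O)c(O[Si](C)(C)C(C)(C)C)cc3O[Si](C(C)(C)C)(C(C)(C)C)Oc23)ccc1O[Si](C)(C)C(C)(C)C
F6 | step 4 | 2-phenyl-4H-1,3,2-benzodioxaborin of 7 (O1–B–O–CH2–C4a ring) | CC(C)(C)[Si](C)(C)Oc1cc2O[Si](C(C)(C)C)(C(C)(C)C)Oc2c2OB(c3ccccc3)OCc12
F7 | step 4 | salicyl alcohol analogue of 8 (CH2OH in place of CHO) | OCc1c(O)c2O[Si](C(C)(C)C)(C(C)(C)C)Oc2cc1O[Si](C)(C)C(C)(C)C
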